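Each of the three dihydrobenzofuran rings holds an O1–C2(H)(4-oxyaryl) unit beside a diarylmethine C3. Every C2–C3 bond is therefore cut back to a diaryl carbene carbon lying ortho to a 4-methoxybenzyl aryl ether. The precursor of the key step is the hydrazone of a ketone that joins this ether-bearing bromoarene to C4 of finished ring B. Oxidation and a chiral dirhodium catalyst give a carbene that inserts into the O–CH2 group: C2–C3 forms, central ring A closes, C3 is set, and acid then moves C2 to trans. One bromo aldehyde feeds all three cycles. Phenols are unmasked before the Heck coupling, sparing the styryl unit from BBr3.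

Key step: step 11

Labels:
- Benzofuran numbering (O1, C2, C3, C3a, C4 to C7, C7a) is used inside each ring system.
- Ring B is the first-built unit. It bears the 3,5-dioxygenated phenyl group and is 2R,3R.
- Ring A is the central unit and is 2S,3S.
- Ring C is the third unit. It bears the styryl arm and is 2R,3R.
- All three rings are trans and the alkene is E.
- PMB = 4-methoxybenzyl; An = 4-methoxyphenyl.
- BrAr = 2-bromo-4-methoxy-6-(PMB-oxy)phenyl.
- B-yl = (2R,3R)-3-(3,5-dimethoxyphenyl)-6-methoxy-2-An-2,3-dihydrobenzofuran-4-yl.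
- AB-yl = (2S,3S)-6-methoxy-2-An-3-(B-yl)-2,3-dihydrobenzofuran-4-yl.
- PTAD = N-phthaloyl-(1-adamantyl)glycinate.

In each of steps 7, 11 and 15, whichever antipode of Rh2(PTAD)4 delivers the drawn C3 centre is taken; step 7 will show the sense of induction.

Step 1
Reactants: 1 1-bromo-3,5-dimethoxybenzene
Product: 2 2-bromo-4,6-dimethoxybenzaldehyde
Conditions: POCl3, DMF, 0 to 90 °C; then ice-water
Reagents that add atoms: N,N-dimethylformamide CN(C)C=O; water O
Why: Vilsmeier-Haack formylation, in which the chloroiminium ion attacks the ring position para to one methoxy group and ortho to the other (next to bromine) in preference to the site flanked by both methoxy groups, and water then hydrolyses the aryl iminium salt to the aldehyde.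

Step 2
Reactants: 2 2-bromo-4,6-dimethoxybenzaldehyde
Product: 3 2-bromo-6-hydroxy-4-methoxybenzaldehyde
Conditions: BCl3 (1.2 equiv), CH2Cl2, -78 to 0 °C; then H2O
Reagents that add atoms: none
Why: Chelation-directed aryl methyl ether cleavage, because BCl3 bridges the aldehyde oxygen and the neighbouring methoxy oxygen in a six-membered chelate, so chloride removes only that methyl group and the para methoxy group stays.

Step 3
Reactants: 3 2-bromo-6-hydroxy-4-methoxybenzaldehyde; 4 4-methoxybenzyl chloride
Product: 5 2-bromo-4-methoxy-6-(4-methoxybenzyloxy)benzaldehyde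
Conditions: K2CO3, n-Bu4NI (cat.), DMF, 50 °C
Reagents that add atoms: none
Why: Williamson ether synthesis, the phenoxide displacing chloride from a reactive benzylic halide to install the O–CH2–An unit that later supplies O1, C2 and the 2-aryl group of each ring.

Step 4
Reactants: 1 1-bromo-3,5-dimethoxybenzene; 5 2-bromo-4-methoxy-6-(4-methoxybenzyloxy)benzaldehyde
Product: 7 (BrAr)(3,5-dimethoxyphenyl)methanol (racemic), via Grignard reagent 6 (not isolated)
Conditions: 1, Mg, THF, reflux; then 5, THF, 0 °C; H2O quench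
Reagents that add atoms: none
Why: Grignard addition to a non-enolisable aldehyde, which is far faster than any magnesium-bromine exchange at the aryl bromide of 5; the neutral quench spares the easily ionised carbinol, whose stereocentre is erased in step 5.

Step 5
Reactants: 7 (BrAr)(3,5-dimethoxyphenyl)methanol
Product: 8 (BrAr)(3,5-dimethoxyphenyl)methanone
Conditions: Dess-Martin periodinane, pyridine, CH2Cl2, 0 °C to rt
Reagents that add atoms: none
Why: Dess-Martin oxidation of a hindered benzhydrol under buffered, non-acidic conditions that leave the PMB ether, the methyl ethers and the aryl bromide alone.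

Step 6
Reactants: 8 (BrAr)(3,5-dimethoxyphenyl)methanone
Product: 9 hydrazone of 8 (E/Z mixture)
Conditions: N2H4 (anhydrous, excess), N2H4·2HCl (cat.), n-BuOH, 120 °C, sealed tube
Reagents that add atoms: hydrazine NN
Why: Acid-catalysed hydrazone formation, in which the hydrazinium salt activates the doubly ortho-substituted carbonyl group, the large excess of hydrazine suppresses azine formation, and the electron-rich C–Br bond resists substitution.

Step 7
Reactants: 9 hydrazone of 8
Product: 12 (2R,3R)-4-bromo-3-(3,5-dimethoxyphenyl)-6-methoxy-2-An-2,3-dihydrobenzofuran (trans ring B bromide), via diaryldiazomethane 10 (not isolated), via cis ring B bromide 11 (not isolated)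
Conditions: MnO2 (10 equiv), CH2Cl2, rt; Rh2(PTAD)4 (1 mol %, the enantiomer that gives 3R), 0 °C; filter through Celite; TFA, 0 °C, short contact, evaporate; recrystallise
Reagents that add atoms: none
Why: Enantioselective intramolecular C–H insertion of a donor/donor dirhodium carbene, in which MnO2 gives diazo compound 10, the chiral catalyst sets C3 as R while the carbene carbon bonds to the O–CH2 carbon in a 1,5-closure that should give mainly cis 11, TFA then equilibrates C2 to R (trans) through reversible opening of the 4-methoxybenzylic C2–O1 bond, and recrystallisation should raise the enantiomeric purity.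

Step 8
Reactants: 12 trans ring B bromide; 5 2-bromo-4-methoxy-6-(4-methoxybenzyloxy)benzaldehyde
Product: 14 (BrAr)(B-yl)methanol (both carbinol epimers), via aryllithium 13 (not isolated)
Conditions: 12, t-BuLi (2.0 equiv), THF, -78 °C; then 5, -78 to -20 °C; H2O quench
Reagents that add atoms: none
Why: Bromine-lithium exchange followed by 1,2-addition to a non-enolisable aldehyde; at -78 °C exchange outruns removal of the doubly benzylic C3–H, carbonyl addition outruns exchange with the bromide of 5, and the new carbinol centre does not matter because step 9 removes it.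

Step 9
Reactants: 14 (BrAr)(B-yl)methanol
Product: 15 (BrAr)(B-yl)methanone
Conditions: Dess-Martin periodinane, pyridine, CH2Cl2, 0 °C to rt
Reagents that add atoms: none
Why: Dess-Martin oxidation converges both carbinol epimers on one ketone under buffered conditions that cannot ionise the C2–O1 bond of ring B or cleave the PMB ether.

Step 10
Reactants: 15 (BrAr)(B-yl)methanone
Product: 16 hydrazone of 15 (E/Z mixture)
Conditions: N2H4 (anhydrous, excess), N2H4·2HCl (cat.), n-BuOH, 130 °C, sealed tube
Reagents that add atoms: hydrazine NN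
Why: Acid-catalysed hydrazone formation pushed by excess small nucleophile, heat and hydrazinium activation of the triply ortho-substituted carbonyl group, under conditions that are too weakly basic for Wolff-Kishner reduction or for epimerisation of ring B.

Step 11
Reactants: 16 hydrazone of 15
Product: 19 (2S,3S)-4-bromo-6-methoxy-2-An-3-(B-yl)-2,3-dihydrobenzofuran (trans ring A on trans ring B), via diaryldiazomethane 17 (not isolated), via cis ring A bromide 18 (not isolated)
Conditions: MnO2 (10 equiv), CH2Cl2, rt; Rh2(PTAD)4 (2 mol %, the enantiomer that gives 3S in ring A), 0 °C; filter through Celite; TFA, 0 °C, short contact, evaporate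
Reagents that add atoms: none
Why: MnO2 dehydrogenates hydrazone 16 to diaryldiazomethane 17, Rh2(PTAD)4 displaces N2 to give a dirhodium carbene with two donor aryl groups, and the carbene carbon takes up a hydridic hydrogen of the ortho O–CH2 group in an asynchronous, hydride-transfer-like C–H insertion that forms the C2–C3 bond. The closest known reaction type is the enantioselective intramolecular C–H insertion of diaryl carbenes, generated with MnO2 from 2-(benzyloxy)benzophenone hydrazones under chiral dirhodium tetracarboxylates, which gives 2,3-diaryl-2,3-dihydrobenzofurans. Ring A (O1–C2–C3–C3a–C7a) closes as a five-membered ring by 1,5-insertion, the carbene carbon becoming C3 and the former benzylic CH2 becoming C2. C3 (S) is set by the chiral ligand sphere of the catalyst, used as the antipode of that in step 7 because ring A has the opposite sense to ring B, whereas C2 should arise mainly cis (18) and is then brought to S (trans) by TFA through reversible heterolysis of the 4-methoxybenzylic C2–O1 bond, which leaves C3 and the already trans ring B unchanged. The step needs catalyst control over the facial bias of the ring B stereocentres and preference for the ether C–H over attack on the neighbouring 3,5-dimethoxyphenyl ring or azine formation; the low electrophilicity of the donor/donor carbene, the double activation of the CH2 by oxygen and the anisyl group, its place five atoms from the carbene carbon and the strain of any closure onto ring B secure this, and a minor C3 epimer is a diastereomer that chromatography removes. The C–Br bond ortho to the carbene carbon is inert to rhodium and ends up as the C4 handle for step 12.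

Step 12
Reactants: 19 ring A–ring B bromide; 5 2-bromo-4-methoxy-6-(4-methoxybenzyloxy)benzaldehyde
Product: 21 (BrAr)(AB-yl)methanol (both carbinol epimers), via aryllithium 20 (not isolated)
Conditions: 19, t-BuLi (2.0 equiv), THF, -78 °C; then 5, -78 to -20 °C; H2O quench
Reagents that add atoms: none
Why: Bromine-lithium exchange and 1,2-addition to the aldehyde as in step 8, with the low temperature protecting both doubly benzylic C3–H bonds and the carbinol centre again being erased in the next step.

Step 13
Reactants: 21 (BrAr)(AB-yl)methanol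
Product: 22 (BrAr)(AB-yl)methanone
Conditions: Dess-Martin periodinane, pyridine, CH2Cl2, 0 °C to rt
Reagents that add atoms: none
Why: Dess-Martin oxidation merges the carbinol epimers into one ketone without acid, so rings A and B and the PMB ether are untouched.

Step 14
Reactants: 22 (BrAr)(AB-yl)methanone
Product: 23 hydrazone of 22 (E/Z mixture)
Conditions: N2H4 (anhydrous, excess), N2H4·2HCl (cat.), n-BuOH, 130 °C, sealed tube
Reagents that add atoms: hydrazine NN
Why: Acid-catalysed hydrazone formation under the same forcing yet weakly basic conditions as step 10, to which ethers, the aryl bromide and the four stereocentres are inert.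

Step 15
Reactants: 23 hydrazone of 22
Product: 26 (2R,3R)-4-bromo-6-methoxy-2-An-3-(AB-yl)-2,3-dihydrobenzofuran (tris(dihydrobenzofuran) bromide with eight methyl ethers), via diaryldiazomethane 24 (not isolated), via cis ring C bromide 25 (not isolated)
Conditions: MnO2 (10 equiv), CH2Cl2, rt; Rh2(PTAD)4 (2 mol %, the enantiomer that gives 3R in ring C), 0 °C; filter through Celite; TFA, 0 °C, short contact, evaporate
Reagents that add atoms: none
Why: Enantioselective intramolecular C–H insertion of a donor/donor dirhodium carbene as in steps 7 and 11, the catalyst enantiomer used in step 7 setting C3 of ring C as R, 1,5-closure onto the O–CH2 carbon forming C2–C3, TFA bringing C2 to R (trans) by reversible C2–O1 heterolysis while the already trans rings A and B stay as they are, and any minor C3 epimer being removable as a diastereomer.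

Step 16
Reactants: 26 tris(dihydrobenzofuran) bromide with eight methyl ethers
Product: 27 octaphenol bromide (26 with all eight OMe groups replaced by OH)
Conditions: BBr3 (excess), CH2Cl2, -78 °C to rt; then ice-water
Reagents that add atoms: none
Why: Boron tribromide cleavage of aryl methyl ethers, placed before the alkene is introduced because a 4-styryl-3-aryl-dihydrobenzofuran would be open to acid-induced seven-membered ring closure, while a transient opening of a C2–O1 bond only returns the favoured trans ring and neither the C3 centres nor the aryl bromide are touched.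

Step 17
Reactants: 27 octaphenol bromide
Product: 28 octaacetate bromide
Conditions: Ac2O, pyridine, DMAP (cat.), CH2Cl2, 0 °C to rt
Reagents that add atoms: acetic anhydride CC(=O)OC(C)=O
Why: DMAP-catalysed O-acetylation masks the eight phenols with groups that tolerate Heck conditions, leave without acid and allow purification on silica gel, and it affects no stereocentre.

Step 18
Reactants: 29 caffeic acid
Product: 31 3,4-diacetoxystyrene, via 4-vinylcatechol 30 (not isolated)
Conditions: Et3N, DMF, 100 °C; then Ac2O, 0 °C to rt, BHT (trace)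
Reagents that add atoms: acetic anhydride CC(=O)OC(C)=O
Why: Base-promoted decarboxylation of a 4-hydroxycinnamic acid through its quinone methide tautomer, followed by O-acetylation in the same flask so that the polymerisation-prone vinylcatechol is never handled.

Step 19
Reactants: 28 octaacetate bromide; 31 3,4-diacetoxystyrene
Product: 32 decaacetate of the target (E alkene)
Conditions: Pd(P(t-Bu)3)2 (10 mol %), Cy2NMe, BHT (trace), 1,4-dioxane, 90 °C
Reagents that add atoms: none
Why: Mizoroki-Heck reaction, in which zerovalent palladium carrying the bulky P(t-Bu)3 inserts into the hindered C4–Br bond of ring C, syn carbopalladation at the terminal alkene carbon and syn β-hydride elimination give the E stilbene, and the hindered amine does not attack the aryl acetates.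

Step 20
Reactants: 32 decaacetate of the target
Product: 33 target CNP0099535.1
Conditions: NH3 (7 M in MeOH), THF, 0 °C to rt, argon; evaporate
Reagents that add atoms: none
Why: Ammonolysis of ten aryl acetates (acyl transfer) needs neither acid nor strong base, so the E alkene, the catechol and all six stereocentres should be kept.

Compound list
1 | 1-bromo-3,5-dimethoxybenzene | COc1cc(Br)cc(OC)c1 | starting material
2 | 2-bromo-4,6-dimethoxybenzaldehyde | COc1cc(Br)c(C=O)c(OC)c1 | intermediate
3 | 2-bromo-6-hydroxy-4-methoxybenzaldehyde | COc1cc(O)c(C=O)c(Br)c1 | intermediate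
4 | 4-methoxybenzyl chloride | COc1ccc(CCl)cc1 | starting material
5 | 2-bromo-4-methoxy-6-(4-methoxybenzyloxy)benzaldehyde | O=Cc1c(Br)cc(OC)cc1OCc1ccc(OC)cc1 | intermediate
6 | 3,5-dimethoxyphenylmagnesium bromide | COc1cc([Mg]Br)cc(OC)c1 | intermediate
7 | (BrAr)(3,5-dimethoxyphenyl)methanol, racemic | COc1ccc(COc2cc(OC)cc(Br)c2C(O)c2cc(OC)cc(OC)c2)cc1 | intermediate
8 | (BrAr)(3,5-dimethoxyphenyl)methanone | COc1ccc(COc2cc(OC)cc(Br)c2C(=O)c2cc(OC)cc(OC)c2)cc1 | intermediate
9 | hydrazone of 8 | COc1ccc(COc2cc(OC)cc(Br)c2C(=NN)c2cc(OC)cc(OC)c2)cc1 | intermediate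
10 | (BrAr)(3,5-dimethoxyphenyl)diazomethane | COc1ccc(COc2cc(OC)cc(Br)c2C(=[N+]=[N-])c2cc(OC)cc(OC)c2)cc1 | intermediate
11 | (2S,3R)-4-bromo-3-(3,5-dimethoxyphenyl)-6-methoxy-2-An-2,3-dihydrobenzofuran, cis | COc1ccc([C@H]2Oc3cc(OC)cc(Br)c3[C@H]2c2cc(OC)cc(OC)c2)cc1 | intermediate
12 | (2R,3R)-4-bromo-3-(3,5-dimethoxyphenyl)-6-methoxy-2-An-2,3-dihydrobenzofuran, trans | COc1ccc([C@@H]2Oc3cc(OC)cc(Br)c3[C@H]2c2cc(OC)cc(OC)c2)cc1 | intermediate
13 | 4-lithio analogue of 12 | COc1ccc([C@@H]2Oc3cc(OC)cc([Li])c3[C@H]2c2cc(OC)cc(OC)c2)cc1 | intermediate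
14 | (BrAr)(B-yl)methanol, both carbinol epimers | COc1ccc(COc2cc(OC)cc(Br)c2C(O)c2cc(OC)cc3c2[C@@H](c2cc(OC)cc(OC)c2)[C@H](c2ccc(OC)cc2)O3)cc1 | intermediate
15 | (BrAr)(B-yl)methanone | COc1ccc(COc2cc(OC)cc(Br)c2C(=O)c2cc(OC)cc3c2[C@@H](c2cc(OC)cc(OC)c2)[C@H](c2ccc(OC)cc2)O3)cc1 | intermediate
16 | hydrazone of 15 | COc1ccc(COc2cc(OC)cc(Br)c2C(=NN)c2cc(OC)cc3c2[C@@H](c2cc(OC)cc(OC)c2)[C@H](c2ccc(OC)cc2)O3)cc1 | intermediate
17 | (BrAr)(B-yl)diazomethane | COc1ccc(COc2cc(OC)cc(Br)c2C(=[N+]=[N-])c2cc(OC)cc3c2[C@@H](c2cc(OC)cc(OC)c2)[C@H](c2ccc(OC)cc2)O3)cc1 | intermediate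
18 | (2R,3S)-4-bromo-6-methoxy-2-An-3-(B-yl)-2,3-dihydrobenzofuran, cis ring A | COc1ccc([C@@H]2Oc3cc(OC)cc(Br)c3[C@@H]2c2cc(OC)cc3c2[C@@H](c2cc(OC)cc(OC)c2)[C@H](c2ccc(OC)cc2)O3)cc1 | intermediate
19 | (2S,3S)-4-bromo-6-methoxy-2-An-3-(B-yl)-2,3-dihydrobenzofuran, trans ring A | COc1ccc([C@H]2Oc3cc(OC)cc(Br)c3[C@@H]2c2cc(OC)cc3c2[C@@H](c2cc(OC)cc(OC)c2)[C@H](c2ccc(OC)cc2)O3)cc1 | intermediate
20 | 4-lithio analogue of 19 | COc1ccc([C@H]2Oc3cc(OC)cc([Li])c3[C@@H]2c2cc(OC)cc3c2[C@@H](c2cc(OC)cc(OC)c2)[C@H](c2ccc(OC)cc2)O3)cc1 | intermediate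
21 | (BrAr)(AB-yl)methanol, both carbinol epimers | COc1ccc([C@H]2Oc3cc(OC)cc(C(O)c4c(Br)cc(OC)cc4OCc4ccc(OC)cc4)c3[C@@H]2c2cc(OC)cc3c2[C@@H](c2cc(OC)cc(OC)c2)[C@H](c2ccc(OC)cc2)O3)cc1 | intermediate
22 | (BrAr)(AB-yl)methanone | COc1ccc([C@H]2Oc3cc(OC)cc(C(=O)c4c(Br)cc(OC)cc4OCc4ccc(OC)cc4)c3[C@@H]2c2cc(OC)cc3c2[C@@H](c2cc(OC)cc(OC)c2)[C@H](c2ccc(OC)cc2)O3)cc1 | intermediate
23 | hydrazone of 22 | COc1ccc([C@H]2Oc3cc(OC)cc(C(=NN)c4c(Br)cc(OC)cc4OCc4ccc(OC)cc4)c3[C@@H]2c2cc(OC)cc3c2[C@@H](c2cc(OC)cc(OC)c2)[C@H](c2ccc(OC)cc2)O3)cc1 | intermediate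
24 | (BrAr)(AB-yl)diazomethane | COc1ccc([C@H]2Oc3cc(OC)cc(C(=[N+]=[N-])c4c(Br)cc(OC)cc4OCc4ccc(OC)cc4)c3[C@@H]2c2cc(OC)cc3c2[C@@H](c2cc(OC)cc(OC)c2)[C@H](c2ccc(OC)cc2)O3)cc1 | intermediate
25 | (2S,3R)-4-bromo-6-methoxy-2-An-3-(AB-yl)-2,3-dihydrobenzofuran, cis ring C | COc1ccc([C@H]2Oc3cc(OC)cc([C@@H]4c5c(Br)cc(OC)cc5O[C@@H]4c4ccc(OC)cc4)c3[C@@H]2c2cc(OC)cc3c2[C@@H](c2cc(OC)cc(OC)c2)[C@H](c2ccc(OC)cc2)O3)cc1 | intermediate
26 | (2R,3R)-4-bromo-6-methoxy-2-An-3-(AB-yl)-2,3-dihydrobenzofuran, trans ring C | COc1ccc([C@H]2Oc3cc(OC)cc([C@@H]4c5c(Br)cc(OC)cc5O[C@H]4c4ccc(OC)cc4)c3[C@@H]2c2cc(OC)cc3c2[C@@H](c2cc(OC)cc(OC)c2)[C@H](c2ccc(OC)cc2)O3)cc1 | intermediate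
27 | octaphenol bromide (26 with OH in place of every OMe) | Oc1ccc([C@H]2Oc3cc(O)cc([C@@H]4c5c(Br)cc(O)cc5O[C@H]4c4ccc(O)cc4)c3[C@@H]2c2cc(O)cc3c2[C@@H](c2cc(O)cc(O)c2)[C@H](c2ccc(O)cc2)O3)cc1 | intermediate
28 | octaacetate bromide | CC(=O)Oc1ccc([C@H]2Oc3cc(OC(C)=O)cc([C@@H]4c5c(Br)cc(OC(C)=O)cc5O[C@H]4c4ccc(OC(C)=O)cc4)c3[C@@H]2c2cc(OC(C)=O)cc3c2[C@@H](c2cc(OC(C)=O)cc(OC(C)=O)c2)[C@H](c2ccc(OC(C)=O)cc2)O3)cc1 | intermediate
29 | caffeic acid, (E)-3-(3,4-dihydroxyphenyl)acrylic acid | OC(=O)/C=C/c1ccc(O)c(O)c1 | starting material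
30 | 4-vinylcatechol | C=Cc1ccc(O)c(O)c1 | intermediate
31 | 3,4-diacetoxystyrene | C=Cc1ccc(OC(C)=O)c(OC(C)=O)c1 | intermediate
32 | decaacetate of the target | CC(=O)Oc1ccc([C@H]2Oc3cc(OC(C)=O)cc([C@@H]4c5c(/C=C/c6ccc(OC(C)=O)c(OC(C)=O)c6)cc(OC(C)=O)cc5O[C@H]4c4ccc(OC(C)=O)cc4)c3[C@@H]2c2cc(OC(C)=O)cc3c2[C@@H](c2cc(OC(C)=O)cc(OC(C)=O)c2)[C@H](c2ccc(OC(C)=O)cc2)O3)cc1 | intermediate
33 | CNP0099535.1 (ring B 2R,3R; ring A 2S,3S; ring C 2R,3R; E alkene) | Oc1ccc([C@H]2Oc3cc(O)cc([C@@H]4c5c(/C=C/c6ccc(O)c(O)c6)cc(O)cc5O[C@H]4c4ccc(O)cc4)c3[C@@H]2c2cc(O)cc3c2[C@@H](c2cc(O)cc(O)c2)[C@H](c2ccc(O)cc2)O3)cc1 | target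

Total step count: 20.
Longest linear sequence: 19 steps from 1 (steps 1 to 17, then 19 and 20). Step 18 is a side branch.

Steps most likely to fail

1. Step 10; step 14 repeats the same risk in a still more crowded setting. Addition of hydrazine to a carbonyl carbon shielded by three ortho substituents may stall. Prolonged heating also invites intramolecular displacement of the ortho bromine by the hydrazone nitrogen. The fallback sets out from 5 and 12 and comes back at 16, and it builds the C=N bond from a nitrile instead of a ketone. Aldehyde 5 is condensed with NH2OH·HCl in pyridine to the aldoxime F1. Ac2O at reflux dehydrates this to 2-bromo-4-methoxy-6-(4-methoxybenzyloxy)benzonitrile F2. Aryllithium 13, made from 12 as in step 8, adds to the linear and sterically undemanding nitrile carbon, and a methanol quench gives the N–H ketimine F3. Transimination with N2H4 and AcOH in EtOH at 60 to 80 °C runs through the protonated, more electrophilic iminium form and should give 16. Compounds 14 and 15 are bypassed.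

2. Step 11.
   - Loss of N2 at rhodium from the crowded diazo compound may be slow enough for azine formation or reoxidation to the ketone to win.
   - The catalyst may not override the facial bias of ring B.
   - The carbene may attack the nearby dimethoxyphenyl ring.
   - In the acid phase, the opened C2 cation may be captured irreversibly by a neighbouring resorcinol ring instead of O1.

   The fallback sets out from 15 and comes back at 19. It makes C2–C3 by carbonyl addition and closes the ring at C2–O1. Corey-Chaykovsky methylene transfer (Me3SI, NaH, DMSO/THF) converts 15 into the diaryl oxirane F4. A Meinwald rearrangement with ZnI2 in toluene gives the diarylacetaldehyde F5. Addition of 4-MeOC6H4MgBr in THF at -78 °C gives the carbinol F6. TFA with pentamethylbenzene in CH2Cl2 at 0 °C then removes the PMB group and ionises the carbinol in one operation. The freed phenol oxygen captures the 4-methoxybenzylic cation to close a trans ring. C3 is under substrate control only here, so 19 has to be separated by chromatography from its ring A (2R,3R) diastereomer F7.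

3. Step 19. Carbopalladation from an arylpalladium species buried beside the C3 substituent may be slower than hydrodebromination, polymerisation of the styrene or loss of acetate groups. The fallback sets out from 28 and comes back at 32, and it forms the alkene by metathesis. A base-free Stille coupling with tributyl(vinyl)stannane (Pd(PPh3)4, toluene, 100 °C) transfers only a small vinyl group and gives the 4-vinyl octaacetate F8. Cross metathesis of this hindered, slowly homodimerising styrene with an excess of 31 (second-generation Hoveyda-Grubbs catalyst, CH2Cl2, 40 °C) should then give the E stilbene 32.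

Further compounds
F1 | step 10 | aldoxime of 5 | COc1ccc(COc2cc(OC)cc(Br)c2C=NO)cc1
F2 | step 10 | 2-bromo-4-methoxy-6-(4-methoxybenzyloxy)benzonitrile | COc1ccc(COc2cc(OC)cc(Br)c2C#N)cc1
F3 | step 10 | (BrAr)(B-yl)methanimine (N–H ketimine) | COc1ccc(COc2cc(OC)cc(Br)c2C(=N)c2cc(OC)cc3c2[C@@H](c2cc(OC)cc(OC)c2)[C@H](c2ccc(OC)cc2)O3)cc1
F4 | step 11 | 2-(BrAr)-2-(B-yl)oxirane | COc1ccc(COc2cc(OC)cc(Br)c2C4(CO4)c2cc(OC)cc3c2[C@@H](c2cc(OC)cc(OC)c2)[C@H](c2ccc(OC)cc2)O3)cc1
F5 | step 11 | 2-(BrAr)-2-(B-yl)acetaldehyde | COc1ccc(COc2cc(OC)cc(Br)c2C(C=O)c2cc(OC)cc3c2[C@@H](c2cc(OC)cc(OC)c2)[C@H](c2ccc(OC)cc2)O3)cc1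
F6 | step 11 | 2-(BrAr)-2-(B-yl)-1-(4-methoxyphenyl)ethanol | COc1ccc(COc2cc(OC)cc(Br)c2C(C(O)c2ccc(OC)cc2)c2cc(OC)cc3c2[C@@H](c2cc(OC)cc(OC)c2)[C@H](c2ccc(OC)cc2)O3)cc1
F7 | step 11 | ring A (2R,3R) diastereomer of 19 | COc1ccc([C@@H]2Oc3cc(OC)cc(Br)c3[C@H]2c2cc(OC)cc3c2[C@@H](c2cc(OC)cc(OC)c2)[C@H](c2ccc(OC)cc2)O3)cc1
F8 | step 19 | 4-vinyl analogue of 28 | CC(=O)Oc1ccc([C@H]2Oc3cc(OC(C)=O)cc([C@@H]4c5c(C=C)cc(OC(C)=O)cc5O[C@H]4c4ccc(OC(C)=O)cc4)c3[C@@H]2c2cc(OC(C)=O)cc3c2[C@@H](c2cc(OC(C)=O)cc(OC(C)=O)c2)[C@H](c2ccc(OC(C)=O)cc2)O3)cc1
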